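X left over has chosen nothing yet, so our ledger of X, the limiting reagent, opens with what remains and closes when each mole stands under X, Q, D or J.

all flasks: X 20 mM; L 48 µM; time 1.5 min

|  | temperature | remark |
|---|---|---|
| ochre | 50 °C |  |
| red |  | at 50 °C until 20 s, from then on at 25 °C |
| green | 25 °C |  |

    X → Q (k1 = 0.00622 s⁻¹, Ea1 = 92.0 kJ mol⁻¹)
    L + Q → L + D (k2 = 336 L mol⁻¹ s⁻¹, Ea2 = 48.0 kJ mol⁻¹)
    L → G (k3 = 0.00806 s⁻¹, Ea3 = 94.0 kJ mol⁻¹)
    Q → J (k4 = 0.00240 s⁻¹, Ea4 = 88.0 kJ mol⁻¹)
    (constants at 25 °C)

- constants are those at 25 °C; use the activation energies for any other temperature

* the flask with the highest share of D in all that became D or J ("all alike" if they lie within 1.5 percentage points) (ochre / red / green / all alike)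
* share of D in all that became D or J, ochre
* share of D in all that became D or J, red
* share of D in all that became D or J, green

The choice is made at Q, which leaves either with L to D or by the leak to J. We therefore follow the pull: the constant of the catalytic step times the concentration of L, over the constant of the leak. This is a selectivity factor, the moles of D made per mole of J at that moment. In green it starts at 6.72; this starting pull, catalytic constant times charged L over leak constant, then sinks as L decays to G.

We do the books for green at 1.5 min. In green, first-order decay leaves X at 57.1 %. In green, L falls to 48.4 % of its charge, which takes the pull down to 3.25. If Q in green rises steadily from nothing, its exits centre on 60.0 s, where the pull is 4.14, so by this estimate D takes 80.6 % of what leaves Q. That pull gives Q in green a total loss constant of 0.0123 s⁻¹, and a chain with this constant leaves Q at 24.6 %. The remaining 18.3 % has exited, as D 14.7 % and J 3.55 %, and the books close.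

Ochre and red start hot, with a pull of 1.93, which is lower than the 3.25 green still has at its end. From there L decays, and red reaches its cooling with L at 4.83 %. So up to 1.5 min, D's share in these two stays below 65.9 %, while in green it stays above 76.5 %. Green must lead, but our reckoning goes no further for ochre and red.

The forecast named green, with 14.2 % (13 % to 15.5 %) for ochre, 28 % (26 % to 30 %) for red and 81.4 % (79.5 % to 83 %) for green, holding that at the lower temperature “the catalyst outpaces the leak”; our own figure for green is 80.6 %.

The simulation gives 14.8 % for ochre, 29.1 % for red and 81.3 % for green, so green leads. Green's books read X 57.1 %, Q 24.6 %, D 14.9 % and J 3.42 %.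

At the end of green, the half-life of Q by the catalytic step is 1.5 min, shorter than the 4.8 min by the leak. At that moment in green, the catalytic step uses Q 3.3 times as fast as the leak. Green read at 2.5 min is the second flask: the starting pull 6.72, decayed to 100 s, gives 3.00, and so a share of 75.0 % for D. The computed share there is 77.3 %.

Its constants are those of an exercise, and the outcome is calculated.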